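## Retrosynthetic overview

1. Guanidine from a primary amine by amidine transfer; allyl sulfone from the sulfide; sulfide from the diterpenyl allylic bromide and N‑Boc‑cysteamine.
2. Both E‑trisubstituted chain alkenes from Zr‑catalysed alkyne carboalumination, joined by a Pd‑catalysed alkenyl iodide/homopropargylzinc coupling.
3. Ring alkyne from the aldehyde (one‑carbon homologation), itself from the allyl side chain by hydroboration.
4. Ring C(Me)=CH from enol triflate/methyl coupling; the C–H(Me) centre from hydroxyl‑directed hydrogenation; the quaternary centre and directing carbinol from a ketoreductase desymmetrisation of achiral 2‑allyl‑2‑methylcyclohexane‑1,3‑dione.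
5. Ring order: the single cyclohexane ring is carried intact from commercial 2‑methylcyclohexane‑1,3‑dione; no ring‑forming step is needed.

Assumption 1: the product is obtained as the guanidinium chloride and neutralised to the free base drawn.
Assumption 2: a ketoreductase of the required (anti‑Prelog) sense for dione 3 is found by panel screening.
Target stereochemistry as planned: ring (1S,6R) with the two vicinal methyls cis, both chain alkenes E.

## Route

**Step 1**
Reactants: 1, 2‑methylcyclohexane‑1,3‑dione; 2, allyl acetate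
Product: 3, 2‑methyl‑2‑(prop‑2‑en‑1‑yl)cyclohexane‑1,3‑dione (achiral)
Conditions: Pd(PPh3)4 (2 mol %), DBU, toluene, 60 °C
Reagents that add atoms: allyl acetate (2), C=CCOC(C)=O (allyl group)
Why: Tsuji–Trost allylation; the soft dione enolate attacks the π‑allyl‑Pd at carbon and any O‑allyl isomer re‑ionises, giving the C‑allylated symmetric dione.

**Step 2**
Reactants: 3
Product: 4, (2R,3R)‑3‑hydroxy‑2‑methyl‑2‑(prop‑2‑en‑1‑yl)cyclohexan‑1‑one (OH cis to allyl)
Conditions: ketoreductase (KRED, anti‑Prelog), NADP+ (cat.), glucose/glucose dehydrogenase, KPi pH 7, 5 % DMSO, 30 °C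
Reagents that add atoms: none (hydride from NADPH)
Why: Ketoreductase‑catalysed desymmetrising reduction of one enantiotopic carbonyl from one face sets the quaternary C2 and carbinol C3 together; this is the first stereo‑defining step.

**Step 3**
Reactants: 4
Product: 5, (2R,3R)‑3‑[(tert‑butyldimethylsilyl)oxy]‑2‑methyl‑2‑(prop‑2‑en‑1‑yl)cyclohexan‑1‑one
Conditions: TBSOTf, 2,6‑lutidine, CH2Cl2, −78 → 0 °C
Reagents that add atoms: TBSOTf, CC(C)(C)[Si](C)(C)OS(=O)(=O)C(F)(F)F
Why: O‑silylation blocks retro‑aldol cleavage of the β‑hydroxy ketone and allows clean enolisation next.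

**Step 4**
Reactants: 5
Product: 6, (5R,6R)‑5‑[(tert‑butyldimethylsilyl)oxy]‑6‑methyl‑6‑(prop‑2‑en‑1‑yl)cyclohex‑1‑en‑1‑yl trifluoromethanesulfonate
Conditions: KHMDS, THF, −78 °C; then PhNTf2, −78 → 0 °C
Reagents that add atoms: PhNTf2, O=S(=O)(N(c1ccccc1)S(=O)(=O)C(F)(F)F)C(F)(F)F
Why: Enolate O‑triflation; only the CH2 side can enolise because the other α‑carbon is quaternary, so the triflate is regiospecific.

**Step 5**
Reactants: 6
Product: 7, tert‑butyl{[(1R,2S)‑2,3‑dimethyl‑2‑(prop‑2‑en‑1‑yl)cyclohex‑3‑en‑1‑yl]oxy}dimethylsilane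
Conditions: MeMgBr, Fe(acac)3 (5 mol %), THF/NMP, −30 → 0 °C
Reagents that add atoms: MeMgBr, C[Mg]Br
Why: Iron‑catalysed (Kochi–Fürstner) cross‑coupling of the alkenyl triflate with MeMgBr installs the ring methyl without touching the silyl ether or allyl group.

**Step 6**
Reactants: 7
Product: 8, 3‑[(1S,6R)‑6‑[(tert‑butyldimethylsilyl)oxy]‑1,2‑dimethylcyclohex‑2‑en‑1‑yl]propan‑1‑ol
Conditions: 9‑BBN, THF, 0 °C → rt; then NaOH, H2O2
Reagents that add atoms: hydrogen peroxide, OO (oxygen of the new OH)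
Why: Anti‑Markovnikov hydroboration–oxidation; 9‑BBN reacts only with the monosubstituted terminal alkene, not the hindered trisubstituted ring alkene.

**Step 7**
Reactants: 8
Product: 9, (1R,2S)‑2‑(3‑hydroxypropyl)‑2,3‑dimethylcyclohex‑3‑en‑1‑ol
Conditions: TBAF, THF, 50 °C
Reagents that add atoms: none
Why: Fluoride desilylation frees the homoallylic ring hydroxyl needed as a directing group.

**Step 8**
Reactants: 9
Product: 10, (1R,2S,3R)‑2‑(3‑hydroxypropyl)‑2,3‑dimethylcyclohexan‑1‑ol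
Conditions: [Ir(cod)(PCy3)(py)]PF6 (5 mol %), H2 (1 atm), CH2Cl2, rt
Reagents that add atoms: none (H2)
Why: Hydroxyl‑directed hydrogenation (Crabtree): Ir bound to the ring OH (and the side‑chain OH on the same face) delivers H2 to that face, so the new methyl is trans to OH and side chain and cis to the quaternary methyl.

**Step 9**
Reactants: 10
Product: 11, 3‑[(1S,2R,6R)‑2‑hydroxy‑1,6‑dimethylcyclohexyl]propyl 2,2‑dimethylpropanoate
Conditions: PivCl (1.1 equiv), pyridine, CH2Cl2, 0 °C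
Reagents that add atoms: pivaloyl chloride, CC(C)(C)C(Cl)=O
Why: Selective acylation of the primary alcohol over the hindered secondary one next to the quaternary carbon.

**Step 10**
Reactants: 11
Product: 12, 3‑[(1S,2R)‑1,2‑dimethyl‑6‑oxocyclohexyl]propyl 2,2‑dimethylpropanoate
Conditions: Dess–Martin periodinane, NaHCO3, CH2Cl2, rt
Reagents that add atoms: none
Why: Mild alcohol oxidation; neither stereocentre is α‑acidic in a way that can epimerise (one is quaternary, the C–H(Me) is β to the ketone).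

**Step 11**
Reactants: 12
Product: 13, 3‑[(1S,6R)‑1,6‑dimethyl‑2‑{[(trifluoromethyl)sulfonyl]oxy}cyclohex‑2‑en‑1‑yl]propyl 2,2‑dimethylpropanoate
Conditions: KHMDS, THF, −78 °C; then PhNTf2, −78 → 0 °C
Reagents that add atoms: PhNTf2, O=S(=O)(N(c1ccccc1)S(=O)(=O)C(F)(F)F)C(F)(F)F
Why: Regiospecific enol triflate formation (only one enolisable α‑carbon); the pivalate has no α‑hydrogens and survives.

**Step 12**
Reactants: 13
Product: 14, 3‑[(1S,6R)‑1,2,6‑trimethylcyclohex‑2‑en‑1‑yl]propyl 2,2‑dimethylpropanoate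
Conditions: MeMgBr, Fe(acac)3 (5 mol %), THF/NMP, −30 → 0 °C
Reagents that add atoms: MeMgBr, C[Mg]Br
Why: Iron‑catalysed alkenyl triflate/MeMgBr cross‑coupling gives the ring C(Me)=CH alkene; the hindered pivalate is inert at this temperature.

**Step 13**
Reactants: 14
Product: 15, 3‑[(1S,6R)‑1,2,6‑trimethylcyclohex‑2‑en‑1‑yl]propan‑1‑ol
Conditions: DIBAL‑H, CH2Cl2, −78 °C
Reagents that add atoms: none
Why: Reductive ester cleavage releases the primary alcohol.

**Step 14**
Reactants: 15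
Product: 16, 3‑[(1S,6R)‑1,2,6‑trimethylcyclohex‑2‑en‑1‑yl]propanal
Conditions: Dess–Martin periodinane, NaHCO3, CH2Cl2, rt
Reagents that add atoms: none
Why: Mild oxidation to the aldehyde, which has no α‑stereocentre.

**Step 15**
Reactants: 16
Product: 17, (5R,6S)‑6‑(but‑3‑yn‑1‑yl)‑1,5,6‑trimethylcyclohex‑1‑ene
Conditions: dimethyl (1‑diazo‑2‑oxopropyl)phosphonate, K2CO3, MeOH, 0 °C → rt
Reagents that add atoms: Ohira–Bestmann reagent, COP(=O)(OC)C(=[N+]=[N-])C(C)=O (one carbon)
Why: Seyferth–Gilbert homologation (Ohira–Bestmann) converts the aldehyde into the terminal alkyne under mild base.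

**Step 16**
Reactants: 17
Product: 18, (5R,6S)‑6‑[(3E)‑4‑iodo‑3‑methylbut‑3‑en‑1‑yl]‑1,5,6‑trimethylcyclohex‑1‑ene
Conditions: AlMe3 (3 equiv), Cp2ZrCl2 (1 equiv), CH2Cl2, 0 °C → rt; then I2, THF, −30 → 0 °C
Reagents that add atoms: trimethylaluminium, C[Al](C)C; iodine, II
Why: Negishi Zr‑catalysed syn‑carboalumination puts Me on the internal carbon and Al on the terminus; iodinolysis with retention gives the E‑alkenyl iodide.

**Step 17**
Reactants: 18; 19, (4‑bromobut‑1‑yn‑1‑yl)trimethylsilane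
Product: 20, trimethyl{(5E)‑6‑methyl‑8‑[(1S,6R)‑1,2,6‑trimethylcyclohex‑2‑en‑1‑yl]oct‑5‑en‑1‑yn‑1‑yl}silane
Conditions: 19, Mg, THF; ZnBr2, THF, 0 °C; then 18, Pd(PPh3)4 (5 mol %), THF, rt
Reagents that add atoms: (4‑bromobut‑1‑yn‑1‑yl)trimethylsilane (19), C[Si](C)(C)C#CCCBr
Why: Negishi sp2–sp3 cross‑coupling of the alkenyl iodide with the homopropargylzinc reagent proceeds with retention of the E geometry.

**Step 18**
Reactants: 20
Product: 21, (5R,6S)‑1,5,6‑trimethyl‑6‑[(3E)‑3‑methyloct‑3‑en‑7‑yn‑1‑yl]cyclohex‑1‑ene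
Conditions: K2CO3, MeOH, rt
Reagents that add atoms: none
Why: Base‑mediated protodesilylation of the alkynylsilane.

**Step 19**
Reactants: 21
Product: 22, (2E,6E)‑3,7‑dimethyl‑9‑[(1S,6R)‑1,2,6‑trimethylcyclohex‑2‑en‑1‑yl]nona‑2,6‑dien‑1‑ol
Conditions: AlMe3 (3 equiv), Cp2ZrCl2 (1 equiv), CH2Cl2, 0 °C → rt; then n‑BuLi, THF, −78 °C; (CH2O)n, −78 °C → rt
Reagents that add atoms: trimethylaluminium, C[Al](C)C; paraformaldehyde, C=O
Why: Second Negishi carboalumination; the alkenylalanate adds to formaldehyde with retention, giving the E‑allylic alcohol directly.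

**Step 20**
Reactants: 22
Product: 23, (5R,6S)‑6‑[(3E,7E)‑9‑bromo‑3,7‑dimethylnona‑3,7‑dien‑1‑yl]‑1,5,6‑trimethylcyclohex‑1‑ene
Conditions: MsCl, Et3N, THF, −40 °C; then LiBr, −40 → 0 °C (used crude)
Reagents that add atoms: lithium bromide, [Li+].[Br-]
Why: Mesylation then SN2 displacement by bromide at the primary allylic carbon, without acid and without allylic transposition.

**Step 21**
Reactants: 23; 24, tert‑butyl N‑(2‑sulfanylethyl)carbamate
Product: 25, tert‑butyl N‑[2‑({(2E,6E)‑3,7‑dimethyl‑9‑[(1S,6R)‑1,2,6‑trimethylcyclohex‑2‑en‑1‑yl]nona‑2,6‑dien‑1‑yl}sulfanyl)ethyl]carbamate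
Conditions: Cs2CO3, DMF, 0 °C → rt
Reagents that add atoms: tert‑butyl N‑(2‑sulfanylethyl)carbamate (24), CC(C)(C)OC(=O)NCCS
Why: Thiolate SN2 S‑alkylation of the primary allylic bromide; the soft nucleophile attacks the α‑carbon.

**Step 22**
Reactants: 25
Product: 26, tert‑butyl N‑[2‑({(2E,6E)‑3,7‑dimethyl‑9‑[(1S,6R)‑1,2,6‑trimethylcyclohex‑2‑en‑1‑yl]nona‑2,6‑dien‑1‑yl}sulfonyl)ethyl]carbamate
Conditions: (NH4)6Mo7O24·4H2O (10 mol %), 30 % H2O2 (4 equiv), EtOH, 0 °C → rt
Reagents that add atoms: hydrogen peroxide, OO (two sulfone oxygens)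
Why: Molybdate‑catalysed peroxide oxidation is chemoselective for sulfur (sulfide to sulfone) over the three trisubstituted alkenes.

**Step 23**
Reactants: 26
Product: 27, 2‑({(2E,6E)‑3,7‑dimethyl‑9‑[(1S,6R)‑1,2,6‑trimethylcyclohex‑2‑en‑1‑yl]nona‑2,6‑dien‑1‑yl}sulfonyl)ethan‑1‑amine
Conditions: TMSOTf, 2,6‑lutidine, CH2Cl2, 0 °C; then MeOH
Reagents that add atoms: none
Why: Buffered, non‑protic Boc cleavage via the silyl carbamate avoids strong acid that could cyclise or isomerise the polyene.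

**Step 24**
Reactants: 27; 28, 1H‑pyrazole‑1‑carboxamidine hydrochloride
Product: 29, agelasidine C, 2‑({(2E,6E)‑3,7‑dimethyl‑9‑[(1S,6R)‑1,2,6‑trimethylcyclohex‑2‑en‑1‑yl]nona‑2,6‑dien‑1‑yl}sulfonyl)ethylguanidine
Conditions: i‑Pr2NEt, DMF, rt; then basic ion‑exchange resin (OH– form)
Reagents that add atoms: 1H‑pyrazole‑1‑carboxamidine hydrochloride (28), NC(=N)n1cccn1.Cl (amidino group)
Why: Amidine transfer to the primary amine (Bernatowicz guanylation) gives the unprotected guanidine with no further deprotection.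

## Compound list

1 | 2‑methylcyclohexane‑1,3‑dione | CC1C(=O)CCCC1=O | starting material
2 | allyl acetate | C=CCOC(C)=O | starting material
3 | 2‑methyl‑2‑allylcyclohexane‑1,3‑dione | C=CCC1(C)C(=O)CCCC1=O | intermediate
4 | (2R,3R)‑3‑hydroxy‑2‑methyl‑2‑allylcyclohexanone | O=C1CCC[C@@H](O)[C@@]1(C)CC=C | intermediate
5 | TBS ether of 4 | O=C1CCC[C@@H](O[Si](C)(C)C(C)(C)C)[C@@]1(C)CC=C | intermediate
6 | enol triflate of 5 | O=S(=O)(OC1=CCC[C@@H](O[Si](C)(C)C(C)(C)C)[C@@]1(C)CC=C)C(F)(F)F | intermediate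
7 | (1R,2S)‑2‑allyl‑2,3‑dimethylcyclohex‑3‑enyl TBS ether | CC1=CCC[C@@H](O[Si](C)(C)C(C)(C)C)[C@@]1(C)CC=C | intermediate
8 | 3‑[(1S,6R)‑6‑(TBSO)‑1,2‑dimethylcyclohex‑2‑enyl]propan‑1‑ol | CC1=CCC[C@@H](O[Si](C)(C)C(C)(C)C)[C@@]1(C)CCCO | intermediate
9 | (1R,2S)‑2‑(3‑hydroxypropyl)‑2,3‑dimethylcyclohex‑3‑en‑1‑ol | CC1=CCC[C@@H](O)[C@@]1(C)CCCO | intermediate
10 | (1R,2S,3R)‑2‑(3‑hydroxypropyl)‑2,3‑dimethylcyclohexan‑1‑ol | C[C@@H]1CCC[C@@H](O)[C@@]1(C)CCCO | intermediate
11 | primary mono‑pivalate of 10 | C[C@@H]1CCC[C@@H](O)[C@@]1(C)CCCOC(=O)C(C)(C)C | intermediate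
12 | 3‑[(1S,2R)‑1,2‑dimethyl‑6‑oxocyclohexyl]propyl pivalate | C[C@@H]1CCCC(=O)[C@@]1(C)CCCOC(=O)C(C)(C)C | intermediate
13 | enol triflate of 12 | C[C@@H]1CCC=C(OS(=O)(=O)C(F)(F)F)[C@@]1(C)CCCOC(=O)C(C)(C)C | intermediate
14 | 3‑[(1S,6R)‑1,2,6‑trimethylcyclohex‑2‑enyl]propyl pivalate | CC1=CCC[C@@H](C)[C@]1(C)CCCOC(=O)C(C)(C)C | intermediate
15 | 3‑[(1S,6R)‑1,2,6‑trimethylcyclohex‑2‑enyl]propan‑1‑ol | CC1=CCC[C@@H](C)[C@]1(C)CCCO | intermediate
16 | 3‑[(1S,6R)‑1,2,6‑trimethylcyclohex‑2‑enyl]propanal | CC1=CCC[C@@H](C)[C@]1(C)CCC=O | intermediate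
17 | (5R,6S)‑6‑(but‑3‑ynyl)‑1,5,6‑trimethylcyclohexene | CC1=CCC[C@@H](C)[C@]1(C)CCC#C | intermediate
18 | (5R,6S)‑6‑[(3E)‑4‑iodo‑3‑methylbut‑3‑enyl]‑1,5,6‑trimethylcyclohexene | CC1=CCC[C@@H](C)[C@]1(C)CC/C(C)=C/I | intermediate
19 | (4‑bromobut‑1‑yn‑1‑yl)trimethylsilane | C[Si](C)(C)C#CCCBr | starting material
20 | TMS‑enyne coupling product | CC1=CCC[C@@H](C)[C@]1(C)CC/C(C)=C/CCC#C[Si](C)(C)C | intermediate
21 | terminal enyne | CC1=CCC[C@@H](C)[C@]1(C)CC/C(C)=C/CCC#C | intermediate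
22 | (2E,6E)‑diterpenyl allylic alcohol | CC1=CCC[C@@H](C)[C@]1(C)CC/C(C)=C/CC/C(C)=C/CO | intermediate
23 | (2E,6E)‑diterpenyl allylic bromide | CC1=CCC[C@@H](C)[C@]1(C)CC/C(C)=C/CC/C(C)=C/CBr | intermediate
24 | tert‑butyl N‑(2‑sulfanylethyl)carbamate | CC(C)(C)OC(=O)NCCS | starting material
25 | N‑Boc aminoethyl allyl sulfide | CC1=CCC[C@@H](C)[C@]1(C)CC/C(C)=C/CC/C(C)=C/CSCCNC(=O)OC(C)(C)C | intermediate
26 | N‑Boc aminoethyl allyl sulfone | CC1=CCC[C@@H](C)[C@]1(C)CC/C(C)=C/CC/C(C)=C/CS(=O)(=O)CCNC(=O)OC(C)(C)C | intermediate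
27 | aminoethyl allyl sulfone | CC1=CCC[C@@H](C)[C@]1(C)CC/C(C)=C/CC/C(C)=C/CS(=O)(=O)CCN | intermediate
28 | 1H‑pyrazole‑1‑carboxamidine hydrochloride | NC(=N)n1cccn1.Cl | starting material
29 | agelasidine C | CC1=CCC[C@@H](C)[C@]1(C)CC/C(C)=C/CC/C(C)=C/CS(=O)(=O)CCN=C(N)N | target

## Summary

Total steps: 24.
Longest linear sequence: 24 (1 → 29; compounds 2, 19, 24 and 28 are purchased).

Three steps most likely to fail, with fallbacks:

- **Step 2 (enzyme of the required sense).** A suitable enzyme for the needed (2R,3R) product must be found by screening. Fallback: change to a hydrolytic desymmetrisation. Reduce 3 to the all‑cis meso diol, then use a lipase either to hydrolyse the meso diacetate or to acylate the meso diol with vinyl acetate (the two directions give opposite enantiomers). Oxidise the free hydroxyl and exchange the acetate for a silyl ether to rejoin at 5.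
- **Step 8 (directed hydrogenation of a hindered trisubstituted alkene next to the quaternary carbon).** Rate or facial selectivity may be poor. Fallback: abandon directed reduction and set the C–H(Me) centre first by Cu/phosphoramidite‑catalysed asymmetric conjugate addition of Me3Al to 2‑methylcyclohex‑2‑enone. Allylate the resulting enolate trans to the new methyl, form the enol triflate, couple with MeMgBr and hydroborate to reach 15.
- **Step 22 (sulfide to sulfone in the presence of three alkenes and an allylic sulfoxide intermediate).** Epoxidation or sulfoxide rearrangement could compete. Fallback: avoid any late oxidant by forming the sulfone directly, alkylating sodium 2‑(Boc‑amino)ethanesulfinate at sulfur with bromide 23 to give 26.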